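**Assumptions.** Atom labels (C1–C20) follow ent-kaurane numbering of the target: acetal carbon C6, ring O–C19H2, C4 (methyl = C18), spiro carbon C10, C20H2–O–C7(=O), ketone C15, C16 (methyl = C17). The enantiomer of the amine catalyst in Step 1 is the one that gives (R)-3; its facial sense must be confirmed experimentally.

## Retrosynthetic overview
1. Ludongnin I ⇐ 16-methylene-15-ketone (exo-face H2 sets C16) ⇐ D ring by Pd(II) cycloalkenylation forming C13–C16.
2. C ring ⇐ Diels–Alder of butadiene onto a spiro alkylidene β-keto δ-lactone (sets C8 and C9).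
3. Spiro δ-lactone (C10) ⇐ Ti(III) epoxide-radical/acrylate coupling on an exo-methylene A-ring methyl acetal.
4. A-ring acetal ⇐ cis-fused β-keto γ-lactone by tethered Claisen acylation ⇐ (R)-3-(hydroxymethyl)-3-methylcyclohexanone.
5. C4 quaternary centre ⇐ organocatalytic asymmetric photochemical radical conjugate addition to 3-methylcyclohexenone. Ring order: A → acetal THF → spiro lactone → C → D.

## Route

**Step 1**
Reactants: 1, 3-methylcyclohex-2-en-1-one; 2, potassium (benzyloxymethyl)trifluoroborate
Product: 3, (R)-3-[(benzyloxy)methyl]-3-methylcyclohexan-1-one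
Conditions: trans-2-(carbazol-9-yl)cyclohexan-1-amine·TFA (single enantiomer, 20 mol %), 4CzIPN (3 mol %), MeCN/H2O 10:1, blue LEDs, 20 °C
Reagents that add atoms: none (all product atoms come from 1 and 2)
Why: Proposed new method: the enone forms a chiral iminium ion whose carbazole shields one face, photoexcited 4CzIPN oxidises 2 to the nucleophilic BnOCH2• radical, which adds to the β-carbon (C4) on the open face, and the α-iminyl radical cation is reduced by the carbazole (electron relay) and hydrolysed, setting the C4 quaternary centre; the closest known reaction type is enantioselective iminium-ion trapping of photogenerated benzodioxolyl and α-amino radicals by β-substituted cyclic enones, which has not been shown for alkoxymethyl radicals from trifluoroborates.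

**Step 2**
Reactants: 3
Product: 4, (R)-3-(hydroxymethyl)-3-methylcyclohexan-1-one
Conditions: H2 (1 atm), 10% Pd/C, EtOAc, rt
Reagents that add atoms: none
Why: Standard benzyl ether hydrogenolysis; the ketone and the quaternary centre are untouched.

**Step 3**
Reactants: 4
Product: 5, (3aR,7aR)-3a-methyltetrahydroisobenzofuran-1,7(3H,7aH)-dione (cis-fused β-keto γ-lactone; C6 lactone carbonyl on C5, ketone at C10)
Conditions: CDI, THF, rt; then t-BuOK (2.2 equiv), THF, 0 °C → rt; aq. HCl
Reagents that add atoms: 1,1'-carbonyldiimidazole, O=C(n1ccnc1)n1ccnc1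
Why: Tethered intramolecular Claisen (Dieckmann-type) C-acylation under equilibrating base, where only the C5 enolate can close the five-membered ring and the β-keto lactone enolate is the thermodynamic sink; C5 is set cis to the C19–O bridge by the ring fusion.

**Step 4**
Reactants: 5
Product: 6, (3aR,7aS)-3a-methyl-7-methylenehexahydroisobenzofuran-1(3H)-one
Conditions: Zn, CH2Br2, TiCl4, THF/CH2Cl2, 0 °C → rt
Reagents that add atoms: dibromomethane, BrCBr
Why: Takai–Lombardo methylenation, a non-basic gem-dimetallic reagent that methylenates the ketone in preference to the lactone and avoids a basic ylide on this acidic β-dicarbonyl.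

**Step 5**
Reactants: 6
Product: 7, (3aR,7aS)-3a-methyl-7-methyleneoctahydroisobenzofuran-1-ol (lactol, anomer mixture)
Conditions: DIBAL-H (1.1 equiv), CH2Cl2, −78 °C
Reagents that add atoms: none
Why: Partial reduction of a γ-lactone to the lactol through the stable aluminium hemiacetal at −78 °C.

**Step 6**
Reactants: 7
Product: 8, (1S,3aR,7aS)-1-methoxy-3a-methyl-7-methyleneoctahydroisobenzofuran
Conditions: MeOH, PPTS (cat.), rt
Reagents that add atoms: methanol, CO
Why: Fischer-type acetalisation via the cyclic oxocarbenium ion under thermodynamic control, placing OMe trans to C10 on C6 (convex face), which is the target C6 configuration.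

**Step 7**
Reactants: 8
Product: 9, spiro-epoxide of 8 at C10/C20 (1-methoxy-3a-methylhexahydrospiro[isobenzofuran-7,2'-oxirane], both C10 epimers)
Conditions: mCPBA, NaHCO3, CH2Cl2, 0 °C
Reagents that add atoms: mCPBA, OOC(=O)c1cccc(Cl)c1
Why: Buffered Prilezhaev epoxidation of the 1,1-disubstituted alkene; the epoxide configuration is irrelevant because C10 becomes a radical in the next step.

**Step 8**
Reactants: 9; 10, 2,2,2-trifluoroethyl acrylate
Product: 11, (1S,3aR,7R,7aR)-1-methoxy-3a-methyloctahydrospiro[isobenzofuran-7,3'-pyran]-6'-one (spiro δ-lactone C20–O–C7(=O)–C8H2–C9H2 on C10)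
Conditions: Cp2TiCl2, Zn dust, 2,4,6-collidine·HCl, THF, rt
Reagents that add atoms: none (C7–C9 come from 10)
Why: Nugent–RajanBabu Ti(III) reductive epoxide opening gives the tertiary C10 radical, which undergoes Giese addition to the acrylate on the face anti to C6 and the axial C19, and the titanium alkoxide then lactonises onto the activated ester, setting C10 with C20 cis to C6.

**Step 9**
Reactants: 11
Product: 12, 5'-acetyl derivative of 11 (α-acetyl δ-lactone, C8 epimers/enol)
Conditions: LDA (2.2 equiv), THF, −78 °C; 1-acetylimidazole, −78 → −40 °C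
Reagents that add atoms: 1-acetylimidazole, CC(=O)n1ccnc1
Why: Crossed Claisen C-acylation of the lactone enolate at C8, the only enolisable position.

**Step 10**
Reactants: 12
Product: 13, 5'-acetyl-4',5'-didehydro derivative of 11 (spiro alkylidene β-keto δ-lactone, C8=C9)
Conditions: PhSeCl, pyridine, CH2Cl2, 0 °C; then 30% H2O2, 0 °C → rt
Reagents that add atoms: none
Why: α-Selenenylation of the β-dicarbonyl followed by selenoxide syn-elimination, which can only go toward C9 and cannot deconjugate because C10 is quaternary.

**Step 11**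
Reactants: 13; 14, buta-1,3-diene
Product: 15, cis-fused Diels–Alder adduct (4R,5R,6S,8S,9S,10R): C8 bears acetyl and the lactone carbonyl, C9–H, new cyclohexene C11–C12=C13–C14
Conditions: butadiene (excess), ZnCl2 (1.0 M in Et2O, 1 equiv), CH2Cl2, 0 °C → rt, sealed tube
Reagents that add atoms: none (C11–C14 come from 14)
Why: Lewis-acid-promoted Diels–Alder on the doubly activated dienophile, with the diene adding suprafacially to the C8=C9 face anti to the more substituted C5 branch of the spiro centre, which sets C9 (C11 anti to C5) and C8 (C14 cis to C11).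

**Step 12**
Reactants: 15
Product: 16, tert-butyldimethylsilyl enol ether of the methyl ketone of 15 (C8–C(OTBS)=CH2)
Conditions: KHMDS, THF, −78 °C; TBSCl
Reagents that add atoms: tert-butyldimethylsilyl chloride, CC(C)(C)[Si](C)(C)Cl
Why: Kinetic enolate O-silylation, where the methyl group is the only enolisable site because C8 is quaternary and base conditions spare the acetal.

**Step 13**
Reactants: 16
Product: 17, bicyclo[3.2.1]octenone (4R,5R,6S,8S,9S,10R,13R): C13–C16H2 bond formed, C15 ketone, C11=C12 alkene
Conditions: Pd(OAc)2 (1.1 equiv), DMSO/MeCN, 45 °C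
Reagents that add atoms: none
Why: Pd(II)-mediated oxidative cycloalkenylation (Saegusa-type, 5-exo) of the silyl enol ether onto the ring alkene at C13, followed by β-hydride elimination toward C11; C13 is fixed by the bridging geometry.

**Step 14**
Reactants: 17
Product: 18, 16-methylene-15-ketone (C16=C17H2), otherwise as 17
Conditions: LiHMDS, THF, −78 °C; Me2N+=CH2 I−, −78 → 0 °C; then MeI; then DBU
Reagents that add atoms: Eschenmoser's salt, C=[N+](C)C.[I-]
Why: Eschenmoser α-methylenation (Mannich reaction, quaternisation, elimination) at C16, the only enolisable position of the ketone.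

**Step 15**
Reactants: 18
Product: 19, ludongnin I
Conditions: H2 (1 atm), 10% Pd/C, EtOAc, rt
Reagents that add atoms: none
Why: Heterogeneous hydrogenation saturates C11=C12 and delivers hydrogen to the exocyclic enone from the open exo face (the C14 side), leaving the C17 methyl endo (16R).

## Compound list
1 | 3-methylcyclohex-2-en-1-one | CC1=CC(=O)CCC1 | starting material
2 | potassium (benzyloxymethyl)trifluoroborate | [K+].F[B-](F)(F)COCc1ccccc1 | starting material
3 | (R)-3-[(benzyloxy)methyl]-3-methylcyclohexan-1-one | c1ccccc1COC[C@]2(C)CCCC(=O)C2 | intermediate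
4 | (R)-3-(hydroxymethyl)-3-methylcyclohexan-1-one | OC[C@]1(C)CCCC(=O)C1 | intermediate
5 | (3aR,7aR)-3a-methyltetrahydroisobenzofuran-1,7(3H,7aH)-dione | O=C1OC[C@]2(C)CCCC(=O)[C@H]12 | intermediate
6 | (3aR,7aS)-3a-methyl-7-methylenehexahydroisobenzofuran-1(3H)-one | O=C1OC[C@]2(C)CCCC(=C)[C@H]12 | intermediate
7 | (3aR,7aS)-3a-methyl-7-methyleneoctahydroisobenzofuran-1-ol (anomers) | OC1OC[C@]2(C)CCCC(=C)[C@H]12 | intermediate
8 | (1S,3aR,7aS)-1-methoxy-3a-methyl-7-methyleneoctahydroisobenzofuran | CO[C@H]1OC[C@]2(C)CCCC(=C)[C@H]12 | intermediate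
9 | C10/C20 spiro-epoxide of 8 (epimers at C10) | CO[C@H]1OC[C@]2(C)CCCC3(CO3)[C@H]12 | intermediate
10 | 2,2,2-trifluoroethyl acrylate | C=CC(=O)OCC(F)(F)F | starting material
11 | (1S,3aR,7R,7aR)-1-methoxy-3a-methyloctahydrospiro[isobenzofuran-7,3'-pyran]-6'-one | CO[C@H]1OC[C@]2(C)CCC[C@]3(COC(=O)CC3)[C@H]12 | intermediate
12 | 5'-acetyl derivative of 11 (C8 epimers) | CO[C@H]1OC[C@]2(C)CCC[C@]3(COC(=O)C(C(C)=O)C3)[C@H]12 | intermediate
13 | 5'-acetyl-4',5'-didehydro derivative of 11 (C8=C9) | CO[C@H]1OC[C@]2(C)CCC[C@]3(COC(=O)C(C(C)=O)=C3)[C@H]12 | intermediate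
14 | buta-1,3-diene | C=CC=C | starting material
15 | Diels–Alder adduct, 8-acetyl Δ12-cyclohexene cis-fused to the δ-lactone (4R,5R,6S,8S,9S,10R) | CO[C@H]1OC[C@]2(C)CCC[C@]3(COC(=O)[C@@]4(C(C)=O)CC=CC[C@H]43)[C@H]12 | intermediate
16 | TBS enol ether of 15 | CO[C@H]1OC[C@]2(C)CCC[C@]3(COC(=O)[C@@]4(C(=C)O[Si](C)(C)C(C)(C)C)CC=CC[C@H]43)[C@H]12 | intermediate
17 | 11,12-didehydro-16-nor-methyl bicyclo[3.2.1]octenone (C16H2, C15=O, C11=C12) | CO[C@H]1OC[C@]2(C)CCC[C@]3(COC(=O)[C@@]45C[C@@H](C=C[C@H]43)CC5=O)[C@H]12 | intermediate
18 | 16-methylene-15-ketone with C11=C12 | CO[C@H]1OC[C@]2(C)CCC[C@]3(COC(=O)[C@@]45C[C@@H](C=C[C@H]43)C(=C)C5=O)[C@H]12 | intermediate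
19 | ludongnin I | CO[C@H]1OC[C@]2(C)CCC[C@]3(COC(=O)[C@@]45C[C@@H](CC[C@H]43)[C@@H](C)C5=O)[C@H]12 | target

## Totals and risks
Total steps: 15. Longest linear sequence: 15 (2, 10 and 14 are commercial).

Steps most likely to fail:

1. **Step 1 (proposed new asymmetric radical conjugate addition).** The alkoxymethyl radical may give low ee or a racemic background reaction. Fallback (known chemistry): chiral primary-amine-catalysed Michael addition of nitromethane to 1 to give (R)-3-methyl-3-(nitromethyl)cyclohexanone, then ketalisation, Nef reaction to the aldehyde, NaBH4 reduction and deketalisation to reach 4 (about four extra steps).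

2. **Step 4 (methylenation of the β-keto lactone).** Titanium enolate formation may block methylenation. Fallback: convert 5 to its enol triflate (Tf2O, i-Pr2NEt), cross-couple with MeMgBr/Fe(acac)3 to the conjugated β-methyl butenolide, then deconjugate by kinetic γ-deprotonation (LDA) and α-protonation to give 6.

3. **Step 13 (Pd(II) cycloalkenylation).** 6-endo closure or simple desilylation may compete. Fallback: epoxidise C12=C13 of 15 on the face anti to the acetyl arm, close the D ring by intramolecular enolate opening of the epoxide at C13 (KHMDS), and remove the resulting C12 alcohol by Barton–McCombie deoxygenation; the saturated ketone then rejoins the route at Step 14, and Step 15 reduces only the exocyclic alkene.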